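The biflavone is disconnected at its only inter-unit bond, from C3' of ring B of the 6-methyl-7-methoxy unit (unit 1) to C8 of ring A of the apigenin unit (unit 2). That carbon pair, ortho to the 4'-OH whose para position is taken by C1', and between O7 and O1 of a phloroglucinol-type ring, is the imprint of an oxidative phenol–arene coupling. One anodic dehydrogenative cross-coupling therefore joins two complete monomers with no prefunctionalization. The precursors are racemic 4'-hydroxy-5,7-dimethoxy-6-methylflavanone, whose ring B is an easily oxidized para-alkylphenol, and tri-O-isopropylapigenin; dehydrogenation and a single BCl3 dealkylation complete the route.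

Key step: step 7

Assumption: the target has no stereocenter and its C3'–C8 biaryl axis is taken as configurationally undefined, so the flavanone intermediates are used as racemates and the axis is not controlled.

Step 1
Reactants: 1 2,6-dimethoxytoluene
Product: 3 3,5-dimethoxy-4-methylphenol, via aryl pinacol boronate 2 (not isolated)
Conditions: [Ir(OMe)(cod)]2 (cat.), 4,4'-di-tert-butyl-2,2'-bipyridine (cat.), B2pin2 (1 equiv), THF, 80 °C; then 30% H2O2, aq. NaOH, 0 °C → rt
Reagents that add atoms: hydrogen peroxide, OO (the phenolic oxygen); bis(pinacolato)diboron, CC1(C)OB(OC1(C)C)B1OC(C)(C)C(C)(C)O1 (boron of intermediate 2 only)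
Why: Iridium-catalysed arene C–H borylation is sterically governed and should reach only C4 of 1, the one C–H with no ortho substituent, and peroxide oxidation of the C–B bond (1,2-aryl shift from boron to oxygen) then gives the phenol in the same pot.

Step 2
Reactants: 3 3,5-dimethoxy-4-methylphenol
Product: 5 1-(6-hydroxy-2,4-dimethoxy-3-methylphenyl)ethanone, via aryl acetate 4 (not isolated)
Conditions: Ac2O (1.2 equiv), BF3·OEt2, 0 → 80 °C; aq. NaOAc work-up
Reagents that add atoms: acetic anhydride, CC(=O)OC(C)=O
Why: O-Acetylation followed by a BF3-mediated Fries rearrangement (Friedel–Crafts-type ortho C-acylation) can reach only the two symmetry-equivalent carbons flanked by OH and OMe because the para carbon carries the methyl group, so a single hydroxyacetophenone with the methyl at the future C6 should form.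

Step 3
Reactants: 6 4-hydroxybenzaldehyde
Product: 7 4-(methoxymethoxy)benzaldehyde
Conditions: MOMCl, iPr2NEt, CH2Cl2, 0 °C → rt
Reagents that add atoms: chloromethyl methyl ether, COCCl
Why: Williamson-type O-alkylation of the phenol with the reactive α-chloro ether masks it as an acetal, which keeps the aldehyde electrophilic and survives the strongly basic aldol step.

Step 4
Reactants: 5 1-(6-hydroxy-2,4-dimethoxy-3-methylphenyl)ethanone; 7 4-(methoxymethoxy)benzaldehyde
Product: 8 (E)-1-(6-hydroxy-2,4-dimethoxy-3-methylphenyl)-3-[4-(methoxymethoxy)phenyl]prop-2-en-1-one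
Conditions: KOH (aq. 50%), EtOH, rt; neutralized cold with AcOH
Reagents that add atoms: none
Why: Claisen–Schmidt (crossed aldol) condensation of the methyl ketone enolate with the non-enolizable aldehyde and E1cB dehydration should give the thermodynamically preferred E-chalcone, the MOM acetal being inert to hydroxide.

Step 5
Reactants: 8 (E)-1-(6-hydroxy-2,4-dimethoxy-3-methylphenyl)-3-[4-(methoxymethoxy)phenyl]prop-2-en-1-one
Product: 10 racemic 2-(4-hydroxyphenyl)-5,7-dimethoxy-6-methylchroman-4-one, via MOM-protected flavanone 9 (not isolated)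
Conditions: NaOAc, EtOH, reflux; aqueous work-up, crude taken on; 3 M HCl, MeOH, 50 °C
Reagents that add atoms: none
Why: Intramolecular oxa-Michael addition (6-endo-trig) of the single free phenol to the enone, which is easy for 2'-hydroxy-6'-alkoxychalcones, closes the dihydropyranone and creates C2 as a racemate (no control is needed because this center is erased in step 8), and acid-catalysed acetal methanolysis then frees the 4'-OH; because the 5-oxygen stays methylated the ring cannot reclose to the 8-methyl isomer.

Step 6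
Reactants: 11 apigenin (5,7-dihydroxy-2-(4-hydroxyphenyl)-4H-chromen-4-one)
Product: 12 5,7-diisopropoxy-2-(4-isopropoxyphenyl)-4H-chromen-4-one (5,7,4'-tri-O-isopropylapigenin)
Conditions: 2-bromopropane (excess), Cs2CO3, DMF, 70 °C, sealed vessel
Reagents that add atoms: 2-bromopropane, CC(C)Br
Why: Williamson etherification alkylates the 7- and 4'-OH readily, and the hydrogen-bonded 5-OH is forced by excess Cs2CO3 and halide in warm DMF, which gives an arene partner with no free phenol and oxidation-resistant ether groups.

Step 7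
Reactants: 10 racemic 2-(4-hydroxyphenyl)-5,7-dimethoxy-6-methylchroman-4-one; 12 5,7,4'-tri-O-isopropylapigenin
Product: 13 racemic 8-[2-hydroxy-5-(5,7-dimethoxy-6-methyl-4-oxochroman-2-yl)phenyl]-5,7-diisopropoxy-2-(4-isopropoxyphenyl)-4H-chromen-4-one
Conditions: boron-doped diamond anode, nickel cathode, undivided cell, constant current (about 2 F per mol of 10); HFIP–MeOH (about 6:1), methyltributylammonium methylsulfate (about 0.1 M), 12 (3 equiv, excess recovered), 10 added slowly by syringe pump, 45 °C
Reagents that add atoms: none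
Why: Proposed new method: ring B of 10 is a para-alkylphenol insulated from the C4 ketone by the sp3 carbon C2, so it should be the most easily oxidized site present, and anodic oxidation at boron-doped diamond turns it into an HFIP-solvated phenoxyl radical (or phenoxonium ion) whose ortho carbon C3' is attacked by C8 of ring A of 12, after which loss of a second electron and two protons rearomatizes both rings while hydrogen is evolved at the cathode. The closest known reaction type is the anodic dehydrogenative cross-coupling of 4-substituted phenols with alkoxyarenes at boron-doped diamond in HFIP, which has not been shown on flavonoid partners. No ring is closed and no stereocenter is created; C2 stays racemic and the new biaryl axis, undefined in the target, is left uncontrolled. The selectivity that matters most is cross- over homo-coupling, which relies on the excess of 12, on a low stationary concentration of 10 through slow addition, and on HFIP hydrogen bonding that shields the phenolic product from further oxidation; the remaining hazard is attack by C8 of ring A of a second molecule of 10. Regiochemistry on the phenol is fixed because the para position is blocked by C1' and the two ortho carbons are equivalent, and on the arene because C8 is flanked by one isopropoxy group and the ring oxygen whereas C6 lies between two isopropoxy groups. Were unit 1 already a flavone, its 4'-OH would be a vinylogous acid conjugated to the pyranone carbonyl and much harder to oxidize, which is why the flavanone oxidation level is used in this step.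

Step 8
Reactants: 13 racemic C3'–C8 linked flavanone–flavone
Product: 14 8-[2-hydroxy-5-(5,7-dimethoxy-6-methyl-4-oxo-4H-chromen-2-yl)phenyl]-5,7-diisopropoxy-2-(4-isopropoxyphenyl)-4H-chromen-4-one
Conditions: DDQ (1.5–2 equiv), 1,4-dioxane, reflux
Reagents that add atoms: none
Why: Quinone dehydrogenation of a flavanone, in which DDQ abstracts hydride from the benzylic, oxygen-bearing C2–H (assisted by the para-hydroxyl of ring B) and the C3 proton is then lost, should give the 4-pyranone and thereby remove the only stereocenter, while the ethers and the pre-formed flavone of unit 2 are inert.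

Step 9
Reactants: 14 protected biflavone
Product: 15 8-[2-hydroxy-5-(5-hydroxy-7-methoxy-6-methyl-4-oxo-4H-chromen-2-yl)phenyl]-5,7-dihydroxy-2-(4-hydroxyphenyl)-4H-chromen-4-one (target CNP0113589.0)
Conditions: BCl3 (1 M in CH2Cl2, excess), CH2Cl2, −78 °C → rt; then ice-water
Reagents that add atoms: none
Why: Lewis-acid ether cleavage with BCl3 removes the three secondary isopropyl ethers through their ionization-prone O–C bonds and the peri 5-OMe of unit 1 through a six-membered dichloroboron chelate with the C4 carbonyl, whereas the unchelated primary 7-OMe has neither activation and should be retained.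

Compound list
1 | 2,6-dimethoxytoluene | COc1cccc(OC)c1C | starting material
2 | 2-(3,5-dimethoxy-4-methylphenyl)-4,4,5,5-tetramethyl-1,3,2-dioxaborolane (formed in step 1, not isolated) | COc1cc(B2OC(C)(C)C(C)(C)O2)cc(OC)c1C | intermediate
3 | 3,5-dimethoxy-4-methylphenol | COc1cc(O)cc(OC)c1C | intermediate
4 | 3,5-dimethoxy-4-methylphenyl acetate (formed in step 2, not isolated) | CC(=O)Oc1cc(OC)c(C)c(OC)c1 | intermediate
5 | 1-(6-hydroxy-2,4-dimethoxy-3-methylphenyl)ethanone | CC(=O)c1c(O)cc(OC)c(C)c1OC | intermediate
6 | 4-hydroxybenzaldehyde | O=Cc1ccc(O)cc1 | starting material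
7 | 4-(methoxymethoxy)benzaldehyde | COCOc1ccc(C=O)cc1 | intermediate
8 | (E)-1-(6-hydroxy-2,4-dimethoxy-3-methylphenyl)-3-[4-(methoxymethoxy)phenyl]prop-2-en-1-one | COCOc1ccc(/C=C/C(=O)c2c(O)cc(OC)c(C)c2OC)cc1 | intermediate
9 | racemic 5,7-dimethoxy-2-[4-(methoxymethoxy)phenyl]-6-methylchroman-4-one (formed in step 5, not isolated) | COCOc1ccc(C2CC(=O)c3c(OC)c(C)c(OC)cc3O2)cc1 | intermediate
10 | racemic 2-(4-hydroxyphenyl)-5,7-dimethoxy-6-methylchroman-4-one | COc1cc2OC(c3ccc(O)cc3)CC(=O)c2c(OC)c1C | intermediate
11 | apigenin | O=c1cc(-c2ccc(O)cc2)oc2cc(O)cc(O)c12 | starting material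
12 | 5,7-diisopropoxy-2-(4-isopropoxyphenyl)-4H-chromen-4-one | CC(C)Oc1ccc(-c2cc(=O)c3c(OC(C)C)cc(OC(C)C)cc3o2)cc1 | intermediate
13 | racemic 8-[2-hydroxy-5-(5,7-dimethoxy-6-methyl-4-oxochroman-2-yl)phenyl]-5,7-diisopropoxy-2-(4-isopropoxyphenyl)-4H-chromen-4-one | COc1cc2OC(c3ccc(O)c(-c4c(OC(C)C)cc(OC(C)C)c5c(=O)cc(-c6ccc(OC(C)C)cc6)oc45)c3)CC(=O)c2c(OC)c1C | intermediate
14 | 8-[2-hydroxy-5-(5,7-dimethoxy-6-methyl-4-oxo-4H-chromen-2-yl)phenyl]-5,7-diisopropoxy-2-(4-isopropoxyphenyl)-4H-chromen-4-one | COc1cc2oc(-c3ccc(O)c(-c4c(OC(C)C)cc(OC(C)C)c5c(=O)cc(-c6ccc(OC(C)C)cc6)oc45)c3)cc(=O)c2c(OC)c1C | intermediate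
15 | 8-[2-hydroxy-5-(5-hydroxy-7-methoxy-6-methyl-4-oxo-4H-chromen-2-yl)phenyl]-5,7-dihydroxy-2-(4-hydroxyphenyl)-4H-chromen-4-one | COc1cc2oc(-c3ccc(O)c(-c4c(O)cc(O)c5c(=O)cc(-c6ccc(O)cc6)oc45)c3)cc(=O)c2c(O)c1C | target

Total step count: 9. Longest linear sequence: 7 steps (steps 1, 2, 4, 5, 7, 8, 9, from 1 to 15).

Steps most likely to fail

Step 7 (proposed new method). The phenol partner may homo-couple through the nucleophilic C8 of its own ring A, the biaryl phenol formed may be oxidized further, or the arene partner may be attacked at C6. The fallback uses known Suzuki–Miyaura chemistry, sets out from 6 and 12 (5 joins on the way) and returns to the route at 13. Compound 6 would be monobrominated ortho to the hydroxyl (Br2, AcOH, 0 °C) to 3-bromo-4-hydroxybenzaldehyde F1 and protected (MOMCl, iPr2NEt) as 3-bromo-4-(methoxymethoxy)benzaldehyde F2. Miyaura borylation (B2pin2, Pd(dppf)Cl2, KOAc, dioxane, 90 °C) would then give 4-(methoxymethoxy)-3-(4,4,5,5-tetramethyl-1,3,2-dioxaborolan-2-yl)benzaldehyde F3. In parallel 12 would be iodinated (I2, CF3CO2Ag, CH2Cl2) at C8, the usual site of electrophilic substitution in 5,7-dialkoxyflavones, to 8-iodo-5,7-diisopropoxy-2-(4-isopropoxyphenyl)-4H-chromen-4-one F4. Cross-coupling of F3 with F4 (Pd(OAc)2, SPhos, K3PO4, toluene–H2O, 90 °C) should give the biaryl aldehyde 3-[5,7-diisopropoxy-2-(4-isopropoxyphenyl)-4-oxo-4H-chromen-8-yl]-4-(methoxymethoxy)benzaldehyde F5. Claisen–Schmidt condensation of F5 with 5 (KOH, EtOH, rt) would give the flavone-bearing E-chalcone F6, and NaOAc in refluxing EtOH would close it to the MOM-protected flavanone–flavone F7. HCl in MeOH would finally remove the acetal and deliver 13.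

Step 8. The quinone may oxidize the free, electron-rich biaryl phenol instead of the C2–H, or the dehydrogenation may stall. The fallback masks the phenol and switches to an iodination–elimination mechanism; it sets out from 13 and returns at 14. Acetylation (Ac2O, pyridine, rt) would give the 4'-O-acetyl flavanone–flavone F8, catalytic I2 in DMSO at 120 °C (α-iodination, loss of HI, reoxidation of iodide by DMSO) the 4'-O-acetyl biflavone F9, and K2CO3 in MeOH at rt would remove the acetate to give 14.

Step 9. The two unchelated isopropyl ethers may be cleaved incompletely under conditions mild enough to keep the 7-OMe, or the 7-methyl may be lost when the reaction is forced. The fallback separates the two cleavage modes, sets out from 14 and returns at 15. A limited amount of BCl3 in CH2Cl2 at −78 °C would cleave only the two peri, chelation-activated ethers (5-OMe of unit 1 and 5-O-isopropyl of unit 2) to 8-[2-hydroxy-5-(5-hydroxy-7-methoxy-6-methyl-4-oxo-4H-chromen-2-yl)phenyl]-5-hydroxy-7-isopropoxy-2-(4-isopropoxyphenyl)-4H-chromen-4-one F10. AlCl3 in CH2Cl2 at rt, which dealkylates secondary isopropyl aryl ethers by ionization and leaves methyl ethers, would then give 15.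

Further compounds
F1 | step 7 | 3-bromo-4-hydroxybenzaldehyde | O=Cc1ccc(O)c(Br)c1
F2 | step 7 | 3-bromo-4-(methoxymethoxy)benzaldehyde | COCOc1ccc(C=O)cc1Br
F3 | step 7 | 4-(methoxymethoxy)-3-(4,4,5,5-tetramethyl-1,3,2-dioxaborolan-2-yl)benzaldehyde | COCOc1ccc(C=O)cc1B1OC(C)(C)C(C)(C)O1
F4 | step 7 | 8-iodo-5,7-diisopropoxy-2-(4-isopropoxyphenyl)-4H-chromen-4-one | CC(C)Oc1ccc(-c2cc(=O)c3c(OC(C)C)cc(OC(C)C)c(I)c3o2)cc1
F5 | step 7 | 3-[5,7-diisopropoxy-2-(4-isopropoxyphenyl)-4-oxo-4H-chromen-8-yl]-4-(methoxymethoxy)benzaldehyde | COCOc1ccc(C=O)cc1-c1c(OC(C)C)cc(OC(C)C)c2c(=O)cc(-c3ccc(OC(C)C)cc3)oc12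
F6 | step 7 | (E)-chalcone from F5 and 5, 8-{5-[3-(6-hydroxy-2,4-dimethoxy-3-methylphenyl)-3-oxoprop-1-enyl]-2-(methoxymethoxy)phenyl}-5,7-diisopropoxy-2-(4-isopropoxyphenyl)-4H-chromen-4-one | COCOc1ccc(/C=C/C(=O)c2c(O)cc(OC)c(C)c2OC)cc1-c1c(OC(C)C)cc(OC(C)C)c2c(=O)cc(-c3ccc(OC(C)C)cc3)oc12
F7 | step 7 | racemic 8-[5-(5,7-dimethoxy-6-methyl-4-oxochroman-2-yl)-2-(methoxymethoxy)phenyl]-5,7-diisopropoxy-2-(4-isopropoxyphenyl)-4H-chromen-4-one | COCOc1ccc(C2CC(=O)c3c(OC)c(C)c(OC)cc3O2)cc1-c1c(OC(C)C)cc(OC(C)C)c2c(=O)cc(-c3ccc(OC(C)C)cc3)oc12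
F8 | step 8 | racemic 4'-O-acetate of 13 | CC(=O)Oc1ccc(C2CC(=O)c3c(OC)c(C)c(OC)cc3O2)cc1-c1c(OC(C)C)cc(OC(C)C)c2c(=O)cc(-c3ccc(OC(C)C)cc3)oc12
F9 | step 8 | 4'-O-acetate of 14 | CC(=O)Oc1ccc(-c2cc(=O)c3c(OC)c(C)c(OC)cc3o2)cc1-c1c(OC(C)C)cc(OC(C)C)c2c(=O)cc(-c3ccc(OC(C)C)cc3)oc12
F10 | step 9 | 8-[2-hydroxy-5-(5-hydroxy-7-methoxy-6-methyl-4-oxo-4H-chromen-2-yl)phenyl]-5-hydroxy-7-isopropoxy-2-(4-isopropoxyphenyl)-4H-chromen-4-one | COc1cc2oc(-c3ccc(O)c(-c4c(OC(C)C)cc(O)c5c(=O)cc(-c6ccc(OC(C)C)cc6)oc45)c3)cc(=O)c2c(O)c1C
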